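## The problem

The target 24 is a diaryl ether of two densely substituted benzene rings and has no stereocentre, so the task is one of regiochemistry, not stereocontrol. Prenyl means 3-methylbut-2-en-1-yl throughout. Ring A is a methyl benzoate whose two ortho positions carry a prenyl ether and the bridging oxygen. Ring B carries five different substituents in fixed order: bridging oxygen on C1', prenyl ether on C2', methoxy on C4', C-prenyl on C5' and hydroxymethyl (C7') on C6', with only C3' bearing hydrogen. The bridging oxygen is flanked by three ortho substituents, so a late aryl–oxygen coupling of two finished rings is the least attractive bond to make. Placing a C-prenyl group, a one-carbon unit and two different oxygens on ring B by successive aromatic substitutions would be ambiguous at almost every stage. The aryl prenyl ethers and the C-prenyl group rule out strong acid, heating (Claisen shift), hydrogenation and electrophilic reagents late in the route. The benzylic alcohol sits across the ether from the ring A ester and could lactonise to an eight-membered ring under forcing base. The feature that opens the molecule is the oxygen pattern of ring B. The oxygens on C2' and C4' are meta with C3'–H between them and C6' carries a carbon substituent, so C1'–C6' can be read as a chain with carbonyls at C2', C4' and C6' and the ring A aryloxy group on terminal C1'. An aldol bond from C1' to C6' folds that chain into the ring, and the diaryl ether can be made beforehand as a plain alkyl aryl ether.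

## Retrosynthesis

**24 back to 22 by way of 23.** No skeletal bond is cut. The benzylic alcohol of 24 is traced to aldehyde 23 and that to the dimethyl acetal 22. The acetal is the form C7' must have during ring construction, because it activates the C6' ketone and gives it no usable enolate on that side. A protected hydroxymethyl group would instead offer a C7' enolate able to close a wrong six-membered ring onto C2'. The forward steps need an acid mild enough to spare two aryl prenyl ethers and a hydride that leaves the hindered benzoate alone.

**22 to 19 and two molecules of 20.** Both oxygen–prenyl bonds are cut together, leaving bisphenol 19. Prenylating ring A at the outset would be the obvious alternative. Against it, the free ring A phenol is a salicylate and is present as its phenoxide during the ring closure, which switches the neighbouring ester off as an electrophile, and one alkylation step is saved. The forward reaction has to alkylate a free and a chelated phenol on oxygen.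

**19 to 16 (the key cut).** The C1'–C6' bond is cut as an aldol retron, which opens ring B to the chain 16. It is a 2-oxo-4-methoxy-enone-6-one with the acetal on C7', the prenyl group on C5' and the ring A aryloxy group on C1'. The neighbouring cuts are the diaryl ether bond (coupling of a tri-ortho-substituted pair) and the substituent bonds of a preformed resorcinol (regiochemistry open). The aldol cut removes the aromatic ring altogether and lets chain order dictate every position. The forward reaction must close through carbon, not oxygen, and must distinguish the C2' and C4' oxygens. Both are settled by carrying C4' as a methyl enol ether.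

**16 to 12 and 3.** The C2'–C3' bond is cut, dividing the chain into the aryloxyacetyl Weinreb amide 3 and the five-carbon enone 12, whose methyl group is C3'. The alternative is to cut O–C1' and alkylate 1 with a chloromethyl ketone of the whole chain. That would put a Favorskii-prone, enolisable electrophile under base. The forward reaction is a gamma-acylation of dienolate 13 and must not be undone by proton transfer to the more acidic product, hence the Weinreb amide.

**3 to 1 and 2.** The O–C1' bond is cut: a mono-alkylation of the symmetrical resorcinol 1 with the commercial chloroacetamide 2. This is where the future diaryl ether oxygen is attached to what will become ring B, by SN2 chemistry.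

**12 to 10 and 11.** The C5'–CH2 bond of the C-prenyl group is cut to vinyl iodide 10 and prenylstannane 11. The alternative, C-prenylation of the parent 1,3-diketone followed by O-methylation, leaves open which carbonyl becomes the enol ether. The forward Stille coupling has to deliver the linear prenyl isomer.

**10 to 8 by way of 9.** The C–I bond and then the C4'–OMe bond are removed, leading to ynone 8. Conjugate addition of methanol can only place the oxygen on the beta carbon, so the position of the alkyne fixes which carbonyl of the chain is masked.

**8 to 5 and 6, and 5 to 4.** The C5'–C6' bond is cut to propynyl Grignard reagent 6 and Weinreb amide 5, made from ester 4. Direct addition of 6 to ester 4 risks double addition, and the amide removes that risk at the cost of one step.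

## Roads not taken

**Alternative 1:** The cut removes C1'–C6', C4'–C5' and C3'–C4' at once. A zerovalent chromium aryloxy(alkenyl)carbene A1, tethered through the ring A ester to a prenyl-substituted propargylic alcohol, would on warming in dilute solution insert the alkyne and then carbon monoxide and cyclise to the dibenzodioxocinone A2.
- Merits: three carbon–carbon bonds, ring B and an eight-membered lactone are formed in one step, and the tether fixes which alkyne carbon becomes C5' and which C6'. Opening the lactone of A2 with methoxide would unveil the methyl ester and the benzylic alcohol together, which is more economical than the acetal, aldehyde, alcohol sequence from 22 to 24.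
- Weak points: A1 is an aryloxy carbene complex, a class much less stable than alkoxy carbenes and hard to prepare on a ring that also carries an ester. The benzannulation has to pass through a strained eight-membered tether, where oligomerisation and the cyclobutenone and furan channels compete. A2 is born with the wrong oxygen pattern: a free hydroxyl on C4', which must be methylated, and a tert-butyl ether on C2', which must be removed by acid beside an acid-sensitive C-prenyl group. At least five steps follow.
- Comparison: this road forms more bonds in its key step and matches the chosen plan in regiocontrol. The chosen plan sets against it a precursor, 16, that comes from two routine acyl couplings, a ring closure that needs only Cs2CO3, and a ring born with OMe and OH already differentiated.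

**Alternative 2:** The cut removes the ring A C6–O bond and the C1–carboxyl bond. The phenoxide of the complete ring B phenol A4 would add to the aryne released by fluoride from silyl triflate A3, and the resulting aryl anion would be trapped by carboxylation to give acid A5.
- Merits: the hindered diaryl ether is made by addition to an aryne, not by metal-catalysed coupling, and the alkoxy group of the aryne directs the phenoxide to the distal carbon and the carboxyl between the two oxygens. Ring A never sits next to an enolisable chain, so no acylation of an enolate by the ester can intervene, and in this respect the road is safer than the chosen one.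
- Weak points: the road presupposes A4, the pentasubstituted ring B, which is the hard part of the molecule and would have to come from a separate linear sequence of regiochemically delicate aromatic substitutions. The di-ortho-substituted phenoxide is a poor nucleophile, protonation of the aryl anion competes with carboxylation, and fluoride threatens the silyl ether. Esterification, two acetal deprotections under acid, two prenylations and desilylation follow.
- Comparison: the convergence at the ether is better than in the chosen plan. The chosen plan sets against it that ring B and the ether are solved together, with every substituent of ring B placed by chain order.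

**Alternative 3:** The cut removes C1–C2 and C5–C6 of ring A. The aryl alkynyl ether A6, carrying complete ring B, would undergo a Diels–Alder reaction with ketene acetal diene A7 and aromatise by eliminating the acetal methoxy group to give salicylate A8.
- Merits: ring A is born with its hydroxyl free exactly where the prenyl ether belongs, and A8 is two steps from 24 (prenylation and desilylation), one fewer than from 19. The polarisation of both partners makes the regiochemistry dependable.
- Weak points: like alternative 2, it needs the finished ring B phenol first. A6 must be made from a hindered phenol by a dichlorovinyl ether and strong base sequence. Its alkyne is deactivated as a dienophile by the oxygen on the beta carbon, and the heat then required invites Claisen rearrangement of the C2' prenyl ether to the free C3' position.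
- Comparison: the endgame is shorter and the key step is a reliable reaction type. The chosen plan sets against it a ring B construction with no thermal step and no dependence on a pre-made pentasubstituted phenol.

Key step: step 8

Assumption: the two geometric isomers of the push–pull C4'=C5' enol ether (in 9, 10, 12 and 16) are taken to interconvert readily under base. They are drawn as the isomer with C3' and C6' cis, and the geometry is not treated as a stereochemical problem.

## Route

Step 1
Reactants: 1 methyl 2,6-dihydroxybenzoate; 2 2-chloro-N-methoxy-N-methylacetamide
Product: 3 methyl 2-hydroxy-6-{2-[methoxy(methyl)amino]-2-oxoethoxy}benzoate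
Conditions: K2CO3 (1.1 equiv), 2 (1.0 equiv), DMF, 50 °C
Reagents that add atoms: none
Why: Williamson ether synthesis on one of two equivalent phenols; after the first alkylation the remaining hydroxyl is held in a hydrogen bond to the ester carbonyl and is much less nucleophilic, so mono-alkylation should dominate with one equivalent of the alpha-chloro amide.

Step 2
Reactants: 4 methyl dimethoxyacetate
Product: 5 N,2,2-trimethoxy-N-methylacetamide
Conditions: MeNH(OMe)·HCl, i-PrMgCl, THF, −20 → 0 °C
Reagents that add atoms: N,O-dimethylhydroxylamine hydrochloride, Cl.CNOC
Why: Weinreb amide formation from an ester with the chloromagnesium amide of N,O-dimethylhydroxylamine; the alpha,alpha-dialkoxy ester is activated toward acyl substitution and the acetal is inert to the basic medium.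

Step 3
Reactants: 5 N,2,2-trimethoxy-N-methylacetamide; 6 1-propynylmagnesium bromide
Product: 8 1,1-dimethoxypent-3-yn-2-one, via magnesium hemiaminal adduct 7 (not isolated)
Conditions: THF, −78 → 0 °C; inverse quench into cold 1 M HCl
Reagents that add atoms: none
Why: Weinreb ketone synthesis: the chelated tetrahedral adduct 7 holds until work-up, so only one alkynyl group is delivered; the acidic inverse quench protonates the liberated hydroxylamine before it can add to the ynone.

Step 4
Reactants: 8 1,1-dimethoxypent-3-yn-2-one
Product: 9 (3E)-1,1,4-trimethoxypent-3-en-2-one
Conditions: MeOH, K2CO3 (10 mol %), 0 °C → rt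
Reagents that add atoms: methanol, CO
Why: Base-catalysed conjugate (oxa-Michael) addition of methanol to an ynone; the oxygen can enter only at the beta carbon, which fixes C4' as the masked carbonyl, and the E enol ether is expected as the thermodynamic isomer.

Step 5
Reactants: 9 (3E)-1,1,4-trimethoxypent-3-en-2-one
Product: 10 (3Z)-3-iodo-1,1,4-trimethoxypent-3-en-2-one
Conditions: NIS, MeCN, 0 °C → rt, dark
Reagents that add atoms: N-iodosuccinimide, O=C1CCC(=O)N1I
Why: Electrophilic alpha-iodination of a beta-alkoxy enone: the enol ether makes the alpha carbon the nucleophilic site, and loss of the proton from the oxocarbenium ion restores the conjugated enol ether; the keto acetal is untouched by the neutral reagent.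

Step 6
Reactants: 10 (3Z)-3-iodo-1,1,4-trimethoxypent-3-en-2-one; 11 tributyl(3-methylbut-2-en-1-yl)stannane
Product: 12 (3E)-1,1,4-trimethoxy-3-prenylpent-3-en-2-one
Conditions: Pd2(dba)3 (5 mol %), AsPh3 (20 mol %), CuI (10 mol %), DMF, 45 °C
Reagents that add atoms: none
Why: Stille coupling of an alpha-iodo enone with an allylic stannane: oxidative addition of zerovalent palladium into the electron-poor vinyl iodide is fast, AsPh3 and CuI speed the transmetalation, and coupling at the unsubstituted terminus of the prenyl group gives the linear isomer.

Step 7
Reactants: 12 (3E)-1,1,4-trimethoxy-3-prenylpent-3-en-2-one; 3 methyl 2-hydroxy-6-{2-[methoxy(methyl)amino]-2-oxoethoxy}benzoate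
Product: 16 methyl 2-hydroxy-6-{[(4E)-4,7,7-trimethoxy-2,6-dioxo-5-prenylhept-4-en-1-yl]oxy}benzoate, via lithium dienolate 13 (not isolated), via lithium phenoxide 14 (not isolated), via dilithium hemiaminal adduct 15 (not isolated)
Conditions: 12 added to LiN(SiMe3)2, THF, −78 °C; 3 premixed with LiN(SiMe3)2 (1.0 equiv), THF, −78 °C; combine, −78 → −20 °C; AcOH, −78 °C
Reagents that add atoms: none
Why: Vinylogous deprotonation of the beta-methoxy enone at its gamma-methyl group (the acetal C–H on the other side is not competitively removed) gives dienolate 13, which is acylated at the gamma carbon by the alpha-aryloxy Weinreb amide carried as its lithium phenoxide 14. The tetrahedral adduct 15 survives until the acidic quench, so the more acidic product can neither quench unreacted dienolate nor be acylated twice.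

Step 8
Reactants: 16 methyl 2-hydroxy-6-{[(4E)-4,7,7-trimethoxy-2,6-dioxo-5-prenylhept-4-en-1-yl]oxy}benzoate
Product: 19 methyl 2-[6-(dimethoxymethyl)-2-hydroxy-4-methoxy-5-prenylphenoxy]-6-hydroxybenzoate, via aldol adduct 17 (not isolated), via cyclohexadienone tautomer 18 (not isolated)
Conditions: Cs2CO3 (3 equiv), MeCN, rt → 45 °C, argon; pH 6 phosphate buffer
Reagents that add atoms: none
Why: Intramolecular aldol condensation with aromatisation, the reaction type of biomimetic cyclisations of 3,5-dioxo chains and their enol ethers to resorcinols. Carbonate first ionises the ring A phenol and then enolises the chain reversibly; the C1' enolate (alpha to the C2' ketone and bearing the aryloxy group) adds to the C6' ketone, which is activated by its two alpha-methoxy groups, in a 6-(enolexo)-exo-trig closure that forms C1'–C6' and gives aldol 17. E1cB loss of water across C1'–C6' gives dienone 18, and enolisation of the C2' ketone through C3'–H gives phenol 19, which makes the sequence irreversible. No lasting stereocentre is formed: the two in 17 are destroyed on aromatisation. Carbon over oxygen closure is secured by the methyl enol ether on C4' and the acetal on C7', which leave the chain oxygens only reversible hemiketals to form; the more acidic C3' position can close only a four-membered ring, and its anion serves to equilibrate the C4'=C5' geometry to the isomer that can cyclise. The same masking decides that C4' is born as OMe and C2' as the free phenol. The one competing irreversible path, attack of the C1' enolate on the ring A ester to a five-membered ring (Dieckmann type), should be shut because that ester is the carbonyl of a salicylate anion under the conditions and does not acylate enolates.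

Step 9
Reactants: 19 methyl 2-[6-(dimethoxymethyl)-2-hydroxy-4-methoxy-5-prenylphenoxy]-6-hydroxybenzoate; 20 1-bromo-3-methylbut-2-ene (prenyl bromide)
Product: 22 methyl 2-[6-(dimethoxymethyl)-4-methoxy-5-prenyl-2-(prenyloxy)phenoxy]-6-(prenyloxy)benzoate, via ring B mono-prenyl ether 21 (not isolated)
Conditions: K2CO3, 20 (2.5 equiv), DMF, rt → 50 °C
Reagents that add atoms: none
Why: Twofold Williamson ether synthesis: the unchelated ring B phenol should react first and the chelated ring A phenol on warming; with K2CO3 in DMF, O-alkylation of phenoxides is expected to prevail over C-alkylation.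

Step 10
Reactants: 22 methyl 2-[6-(dimethoxymethyl)-4-methoxy-5-prenyl-2-(prenyloxy)phenoxy]-6-(prenyloxy)benzoate
Product: 23 methyl 2-[6-formyl-4-methoxy-5-prenyl-2-(prenyloxy)phenoxy]-6-(prenyloxy)benzoate
Conditions: PPTS (10 mol %), acetone/H2O (9:1), rt
Reagents that add atoms: water, O
Why: Acid-catalysed hydrolysis of an aryl dimethyl acetal, which ionises far more readily than an aryl prenyl ether; the pyridinium acid is too weak to cleave the prenyl ethers or the ester.

Step 11
Reactants: 23 methyl 2-[6-formyl-4-methoxy-5-prenyl-2-(prenyloxy)phenoxy]-6-(prenyloxy)benzoate
Product: 24 methyl 2-[6-(hydroxymethyl)-4-methoxy-5-prenyl-2-(prenyloxy)phenoxy]-6-(prenyloxy)benzoate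
Conditions: NaBH4, MeOH/THF, 0 °C; aq. NH4Cl
Reagents that add atoms: none
Why: Chemoselective borohydride reduction of the aldehyde; the di-ortho-substituted methyl benzoate is not reduced, and at 0 °C the new alkoxide should not lactonise onto it.

## Compound list

1 | methyl 2,6-dihydroxybenzoate | COC(=O)c1c(O)cccc1O | starting material
2 | 2-chloro-N-methoxy-N-methylacetamide | CON(C)C(=O)CCl | starting material
3 | methyl 2-hydroxy-6-{2-[methoxy(methyl)amino]-2-oxoethoxy}benzoate | COC(=O)c1c(O)cccc1OCC(=O)N(C)OC | intermediate
4 | methyl dimethoxyacetate | COC(OC)C(=O)OC | starting material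
5 | N,2,2-trimethoxy-N-methylacetamide | COC(OC)C(=O)N(C)OC | intermediate
6 | 1-propynylmagnesium bromide | CC#C[Mg]Br | starting material
7 | bromomagnesium 1,1-dimethoxy-2-[methoxy(methyl)amino]pent-3-yn-2-olate | CC#CC(O[Mg]Br)(N(C)OC)C(OC)OC | intermediate
8 | 1,1-dimethoxypent-3-yn-2-one | CC#CC(=O)C(OC)OC | intermediate
9 | (3E)-1,1,4-trimethoxypent-3-en-2-one | C/C(OC)=C\C(=O)C(OC)OC | intermediate
10 | (3Z)-3-iodo-1,1,4-trimethoxypent-3-en-2-one | C/C(OC)=C(I)\C(=O)C(OC)OC | intermediate
11 | tributyl(3-methylbut-2-en-1-yl)stannane | CCCC[Sn](CCCC)(CCCC)CC=C(C)C | starting material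
12 | (3E)-1,1,4-trimethoxy-3-(3-methylbut-2-en-1-yl)pent-3-en-2-one | C/C(OC)=C(CC=C(C)C)\C(=O)C(OC)OC | intermediate
13 | lithium 1,1,4-trimethoxy-3-(3-methylbut-2-en-1-yl)penta-2,4-dien-2-olate (enolate geometry not defined) | C=C(OC)C(CC=C(C)C)=C(O[Li])C(OC)OC | intermediate
14 | lithium 2-(methoxycarbonyl)-3-{2-[methoxy(methyl)amino]-2-oxoethoxy}phenolate | COC(=O)c1c(O[Li])cccc1OCC(=O)N(C)OC | intermediate
15 | dilithium hemiaminal adduct of 13 and 14 (racemic at C2') | COC(=O)c1c(O[Li])cccc1OCC(O[Li])(N(C)OC)C/C(OC)=C(CC=C(C)C)\C(=O)C(OC)OC | intermediate
16 | methyl 2-hydroxy-6-{[(4E)-4,7,7-trimethoxy-5-(3-methylbut-2-en-1-yl)-2,6-dioxohept-4-en-1-yl]oxy}benzoate | COC(=O)c1c(O)cccc1OCC(=O)C/C(OC)=C(CC=C(C)C)\C(=O)C(OC)OC | intermediate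
17 | methyl 2-{[2-(dimethoxymethyl)-2-hydroxy-4-methoxy-3-(3-methylbut-2-en-1-yl)-6-oxocyclohex-3-en-1-yl]oxy}-6-hydroxybenzoate (racemic, both diastereomers) | COC(=O)c1c(O)cccc1OC1C(=O)CC(OC)=C(CC=C(C)C)C1(O)C(OC)OC | intermediate
18 | methyl 2-{[2-(dimethoxymethyl)-4-methoxy-3-(3-methylbut-2-en-1-yl)-6-oxocyclohexa-1,3-dien-1-yl]oxy}-6-hydroxybenzoate | COC(=O)c1c(O)cccc1OC1=C(C(OC)OC)C(CC=C(C)C)=C(OC)CC1=O | intermediate
19 | methyl 2-[6-(dimethoxymethyl)-2-hydroxy-4-methoxy-5-(3-methylbut-2-en-1-yl)phenoxy]-6-hydroxybenzoate | COC(=O)c1c(O)cccc1Oc1c(O)cc(OC)c(CC=C(C)C)c1C(OC)OC | intermediate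
20 | 1-bromo-3-methylbut-2-ene (prenyl bromide) | CC(C)=CCBr | starting material
21 | methyl 2-[6-(dimethoxymethyl)-4-methoxy-5-(3-methylbut-2-en-1-yl)-2-(3-methylbut-2-en-1-yloxy)phenoxy]-6-hydroxybenzoate | COC(=O)c1c(O)cccc1Oc1c(OCC=C(C)C)cc(OC)c(CC=C(C)C)c1C(OC)OC | intermediate
22 | methyl 2-[6-(dimethoxymethyl)-4-methoxy-5-(3-methylbut-2-en-1-yl)-2-(3-methylbut-2-en-1-yloxy)phenoxy]-6-(3-methylbut-2-en-1-yloxy)benzoate | COC(=O)c1c(OCC=C(C)C)cccc1Oc1c(OCC=C(C)C)cc(OC)c(CC=C(C)C)c1C(OC)OC | intermediate
23 | methyl 2-[6-formyl-4-methoxy-5-(3-methylbut-2-en-1-yl)-2-(3-methylbut-2-en-1-yloxy)phenoxy]-6-(3-methylbut-2-en-1-yloxy)benzoate | COC(=O)c1c(OCC=C(C)C)cccc1Oc1c(OCC=C(C)C)cc(OC)c(CC=C(C)C)c1C=O | intermediate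
24 | methyl 2-[6-(hydroxymethyl)-4-methoxy-5-(3-methylbut-2-en-1-yl)-2-(3-methylbut-2-en-1-yloxy)phenoxy]-6-(3-methylbut-2-en-1-yloxy)benzoate | COC(=O)c1c(OCC=C(C)C)cccc1Oc1c(OCC=C(C)C)cc(OC)c(CC=C(C)C)c1CO | target

## Step count and risk

Total steps: 11. Longest linear sequence: 10 steps (steps 2 to 11, from 4).

**Step 8 (key step).**
- Risk: the closure may stall. The chain carries the ring A phenoxide and rests largely as the doubly stabilised C3' anion, in which the C6' carbonyl is deactivated. The share of the C1' enolate is then small, and on prolonged warming cleavage of the C2'–C3' bond by adventitious hydroxide (retro-Claisen) could overtake the aldol.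
- Fallback: one negative charge is taken off the chain by carrying the ring A oxygen as its prenyl ether through the closure. Setting out from 1, mono-prenylation with 20 (K2CO3, acetone) should give methyl 2-hydroxy-6-(prenyloxy)benzoate F1. Alkylation with 2 (K2CO3, DMF) should give the Weinreb amide methyl 2-{2-[methoxy(methyl)amino]-2-oxoethoxy}-6-(prenyloxy)benzoate F2. Acylation of dienolate 13 with F2, as in step 7 but without the extra equivalent of base, should give the chain methyl 2-{[(4E)-4,7,7-trimethoxy-2,6-dioxo-5-prenylhept-4-en-1-yl]oxy}-6-(prenyloxy)benzoate F3. Cs2CO3 in MeCN at 0 °C should close it to methyl 2-[6-(dimethoxymethyl)-2-hydroxy-4-methoxy-5-prenylphenoxy]-6-(prenyloxy)benzoate F4. Prenylation of F4 with 20 comes back to the route at 22.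
- Price of the fallback: in F3 the ring A ester is a neutral benzoate and no longer disarmed, so the closure has to be run cold to keep the Dieckmann path behind the aldol.

**Step 7.**
- Risk: proton transfer in place of bond formation. The dienolate may deprotonate the amide alpha to the aryloxy group, or attack may be slow because the lithium phenoxide 14 aggregates. Acylation at the alpha carbon of the dienolate is a lesser concern.
- Fallback: the acyl donor is exchanged for an aldehyde, a better electrophile that cannot be acylated twice. Setting out from 3, reduction of the Weinreb amide with Cp2Zr(H)Cl (excess, the first equivalent being spent on the phenol; THF, rt) should give methyl 2-hydroxy-6-(2-oxoethoxy)benzoate F5 without touching the ester. Vinylogous aldol addition of 13 (two equivalents, one serving as base for the phenol and returning 12) should give racemic methyl 2-hydroxy-6-{[(4E)-2-hydroxy-4,7,7-trimethoxy-6-oxo-5-prenylhept-4-en-1-yl]oxy}benzoate F6. Parikh–Doering oxidation (SO3·pyridine, DMSO, i-Pr2NEt) comes back to the route at 16.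

**Step 6.**
- Risk: allylic transposition during transmetalation or reductive elimination would deliver the 1,1-dimethylallyl isomer, and protodeiodination may compete.
- Fallback: the allyl group has no such ambiguity. Setting out from 10, Stille coupling with allyltributylstannane under the same catalyst should give (3E)-1,1,4-trimethoxy-3-(prop-2-en-1-yl)pent-3-en-2-one F7. Cross-metathesis of F7 with 2-methylbut-2-ene (second-generation Grubbs catalyst, CH2Cl2, 40 °C), to which the tetrasubstituted enol ether is inert, comes back to the route at 12.

**Step 9.**
- Risk: C-alkylation of the ring B phenoxide at C3', which lies between two oxygens, and incomplete alkylation of the chelated ring A phenol.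
- Fallback: Mitsunobu etherification of 19 with 3-methylbut-2-en-1-ol (PPh3, DIAD, THF) generates no free phenoxide and so cannot alkylate on carbon. It passes through 21 and comes back to the route at 22 without any new compound.

## Further compounds

F1 | step 8 | methyl 2-hydroxy-6-(3-methylbut-2-en-1-yloxy)benzoate | COC(=O)c1c(O)cccc1OCC=C(C)C
F2 | step 8 | methyl 2-{2-[methoxy(methyl)amino]-2-oxoethoxy}-6-(3-methylbut-2-en-1-yloxy)benzoate | COC(=O)c1c(OCC=C(C)C)cccc1OCC(=O)N(C)OC
F3 | step 8 | methyl 2-{[(4E)-4,7,7-trimethoxy-5-(3-methylbut-2-en-1-yl)-2,6-dioxohept-4-en-1-yl]oxy}-6-(3-methylbut-2-en-1-yloxy)benzoate | COC(=O)c1c(OCC=C(C)C)cccc1OCC(=O)C/C(OC)=C(CC=C(C)C)\C(=O)C(OC)OC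
F4 | step 8 | methyl 2-[6-(dimethoxymethyl)-2-hydroxy-4-methoxy-5-(3-methylbut-2-en-1-yl)phenoxy]-6-(3-methylbut-2-en-1-yloxy)benzoate | COC(=O)c1c(OCC=C(C)C)cccc1Oc1c(O)cc(OC)c(CC=C(C)C)c1C(OC)OC
F5 | step 7 | methyl 2-hydroxy-6-(2-oxoethoxy)benzoate | COC(=O)c1c(O)cccc1OCC=O
F6 | step 7 | methyl 2-hydroxy-6-{[(4E)-2-hydroxy-4,7,7-trimethoxy-5-(3-methylbut-2-en-1-yl)-6-oxohept-4-en-1-yl]oxy}benzoate (racemic) | COC(=O)c1c(O)cccc1OCC(O)C/C(OC)=C(CC=C(C)C)\C(=O)C(OC)OC
F7 | step 6 | (3E)-1,1,4-trimethoxy-3-(prop-2-en-1-yl)pent-3-en-2-one | C/C(OC)=C(CC=C)\C(=O)C(OC)OC
F0 | step 9 | none | none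
A1 | alternative 1 | pentacarbonyl[2-tert-butoxy-1-{3-(methoxymethoxy)-2-[(6-methylhept-5-en-2-yn-1-yloxy)carbonyl]phenoxy}prop-2-en-1-ylidene]chromium | C=C(OC(C)(C)C)C(Oc1cccc(OCOC)c1C(=O)OCC#CCC=C(C)C)=[Cr](=C=O)(=C=O)(=C=O)(=C=O)=C=O
A2 | alternative 1 | dibenzodioxocinone lactone with 4'-hydroxy, 2'-tert-butoxy and 5'-prenyl groups on ring B and a 2-(methoxymethoxy) group on ring A | O=C1OCc2c(CC=C(C)C)c(O)cc(OC(C)(C)C)c2Oc2cccc(OCOC)c12
A3 | alternative 2 | 3-(methoxymethoxy)-2-(trimethylsilyl)phenyl trifluoromethanesulfonate | COCOc1cccc(OS(=O)(=O)C(F)(F)F)c1[Si](C)(C)C
A4 | alternative 2 | 2-{[tert-butyl(dimethyl)silyl]oxymethyl}-4-methoxy-6-(methoxymethoxy)-3-(3-methylbut-2-en-1-yl)phenol | Oc1c(OCOC)cc(OC)c(CC=C(C)C)c1CO[Si](C)(C)C(C)(C)C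
A5 | alternative 2 | 2-(methoxymethoxy)-6-[2-(methoxymethoxy)-4-methoxy-5-(3-methylbut-2-en-1-yl)-6-(tert-butyldimethylsilyloxymethyl)phenoxy]benzoic acid | OC(=O)c1c(OCOC)cccc1Oc1c(OCOC)cc(OC)c(CC=C(C)C)c1CO[Si](C)(C)C(C)(C)C
A6 | alternative 3 | methyl 3-[2-(tert-butyldimethylsilyloxymethyl)-4-methoxy-3-(3-methylbut-2-en-1-yl)-6-(3-methylbut-2-en-1-yloxy)phenoxy]prop-2-ynoate | COC(=O)C#COc1c(OCC=C(C)C)cc(OC)c(CC=C(C)C)c1CO[Si](C)(C)C(C)(C)C
A7 | alternative 3 | 1-methoxy-1-(trimethylsilyloxy)buta-1,3-diene (either geometry) | C=CC=C(OC)O[Si](C)(C)C
A8 | alternative 3 | methyl 2-hydroxy-6-[2-(3-methylbut-2-en-1-yloxy)-4-methoxy-5-(3-methylbut-2-en-1-yl)-6-(tert-butyldimethylsilyloxymethyl)phenoxy]benzoate | COC(=O)c1c(O)cccc1Oc1c(OCC=C(C)C)cc(OC)c(CC=C(C)C)c1CO[Si](C)(C)C(C)(C)C
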